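The 22-membered ring is cut at C13-C14, where the fourteen-carbon chain (C1 is the carbinol carbon on ring B) meets ring A through a bare benzylic methylene, C14. A temporary phenylsulfonyl group on C14 makes it the one acidic carbon, so a single deprotonation lets it displace iodide from C13 and close the macrocycle. Reduction then erases the sulfone. The precursor is the open diaryl ether already holding the (R)-C1 silyl ether, the Z C8=C9 alkene, three MOM ethers, the ring A CH2SO2Ph arm and the C13 iodide. Sulfur enters early as an inert sulfide and C13 travels as a chloride, so only one ester ever needs to be addressed.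

Key step: step 18

Remark: chain atoms are numbered C1 (carbinol carbon on ring B) to C14 (benzylic CH2 on ring A). Ring A is the 1,3,5-substituted ring and ring B the 4-aryloxy-3,5-dioxygenated ring. The target SMILES reads as 1R and 8Z, and C14 of sulfone 26 is a transient stereocentre formed as both epimers.

Step 1
Reactants: 1 methyl gallate
Product: 2 methyl 4-(benzyloxy)-3,5-dihydroxybenzoate
Conditions: BnBr (1.0 equiv), KHCO3 (1.5 equiv), KI (cat.), DMF, rt
Reagents that add atoms: benzyl bromide, BrCc1ccccc1
Why: Williamson etherification in which the 4-OH, para to the ester, is the most acidic of the three phenols, so the weak base forms mainly its phenoxide and one equivalent of BnBr caps that oxygen alone.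

Step 2
Reactants: 2 methyl 4-(benzyloxy)-3,5-dihydroxybenzoate
Product: 3 methyl 4-(benzyloxy)-3,5-bis(methoxymethoxy)benzoate
Conditions: MOMCl (3 equiv), iPr2NEt (4 equiv), CH2Cl2, 0 °C to rt
Reagents that add atoms: chloromethyl methyl ether (MOMCl), COCCl
Why: Standard MOM etherification (O-alkylation of the two remaining phenols with a hindered amine base), which leaves the ester and the benzyl ether untouched.

Step 3
Reactants: 3 methyl 4-(benzyloxy)-3,5-bis(methoxymethoxy)benzoate
Product: 4 methyl 4-hydroxy-3,5-bis(methoxymethoxy)benzoate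
Conditions: H2 (1 atm), Pd/C (10 wt %), EtOAc, rt
Reagents that add atoms: none
Why: Catalytic hydrogenolysis cleaves only the benzylic C-O bond, so the central 4-OH is released while the MOM acetals and the ester persist.

Step 4
Reactants: 5 methyl 3-bromo-5-hydroxybenzoate
Product: 6 methyl 3-bromo-5-(methoxymethoxy)benzoate
Conditions: MOMCl (1.5 equiv), iPr2NEt (2 equiv), CH2Cl2, 0 °C to rt
Reagents that add atoms: chloromethyl methyl ether (MOMCl), COCCl
Why: The same MOM etherification applies, and the aryl bromide and ester are inert to MOMCl and amine base.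

Step 5
Reactants: 6 methyl 3-bromo-5-(methoxymethoxy)benzoate
Product: 7 [3-bromo-5-(methoxymethoxy)phenyl]methanol
Conditions: iBu2AlH (2.5 equiv), CH2Cl2, -78 to 0 °C; aq potassium sodium tartrate
Reagents that add atoms: none
Why: Ester reduction by two hydride transfers from iBu2AlH gives the benzylic alcohol, and aryl bromides and MOM ethers are not reduced at this temperature.

Step 6
Reactants: 7 [3-bromo-5-(methoxymethoxy)phenyl]methanol
Product: 8 1-bromo-3-(methoxymethoxy)-5-[(phenylsulfanyl)methyl]benzene
Conditions: PhSSPh (1.5 equiv), PBu3 (1.5 equiv), THF, rt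
Reagents that add atoms: diphenyl disulfide, c1ccc(cc1)SSc1ccccc1
Why: Hata-type redox condensation, in which PBu3 and PhSSPh activate the primary benzylic alcohol as an alkoxyphosphonium ion for SN2 displacement by thiolate, installs sulfur in a form that is neither acidic nor electrophilic.

Step 7
Reactants: 4 methyl 4-hydroxy-3,5-bis(methoxymethoxy)benzoate; 8 1-bromo-3-(methoxymethoxy)-5-[(phenylsulfanyl)methyl]benzene
Product: 9 methyl 3,5-bis(methoxymethoxy)-4-{3-(methoxymethoxy)-5-[(phenylsulfanyl)methyl]phenoxy}benzoate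
Conditions: CuI (20 mol %), picolinic acid (40 mol %), K3PO4 (2 equiv), DMSO, 90 °C
Reagents that add atoms: none
Why: Ullmann-type copper-catalysed diaryl ether coupling with a picolinate ligand suited to doubly ortho-substituted phenols tolerates thioether, MOM and ester groups, and it gives a diaryl ether with a single ester, so the ring A and ring B side arms never have to be told apart.

Step 8
Reactants: 9 methyl 3,5-bis(methoxymethoxy)-4-{3-(methoxymethoxy)-5-[(phenylsulfanyl)methyl]phenoxy}benzoate
Product: 10 N-methoxy-N-methyl-3,5-bis(methoxymethoxy)-4-{3-(methoxymethoxy)-5-[(phenylsulfanyl)methyl]phenoxy}benzamide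
Conditions: MeNH(OMe)·HCl (3 equiv), iPrMgCl (6 equiv), THF, -20 to 0 °C
Reagents that add atoms: N,O-dimethylhydroxylamine hydrochloride, CNOC.Cl
Why: Weinreb amide synthesis by aminolysis of the unhindered methyl ester with the magnesium amide works here because the benzylic sulfide CH2 is far too weakly acidic to be touched.

Step 9
Reactants: 11 7-bromoheptan-1-ol
Product: 12 (7-hydroxyheptyl)triphenylphosphonium bromide
Conditions: PPh3 (1.05 equiv), MeCN, reflux
Reagents that add atoms: triphenylphosphine, c1ccc(cc1)P(c1ccccc1)c1ccccc1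
Why: SN2 quaternisation of PPh3 by the primary bromide runs under neutral conditions, where the free hydroxyl does not interfere.

Step 10
Reactants: 13 5-chloropentan-1-ol
Product: 14 5-chloropentanal
Conditions: TEMPO (10 mol %), PhI(OAc)2 (1.1 equiv), CH2Cl2, rt
Reagents that add atoms: none
Why: Oxoammonium (TEMPO) oxidation with PhI(OAc)2 as terminal oxidant stops at the aldehyde in anhydrous CH2Cl2 and does not affect the alkyl chloride.

Step 11
Reactants: 12 (7-hydroxyheptyl)triphenylphosphonium bromide; 14 5-chloropentanal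
Product: 16 (Z)-12-chlorododec-7-en-1-ol, via sodium oxido ylide 15 (not isolated)
Conditions: NaHMDS (2.1 equiv), THF, 0 °C; then 14, -78 °C to rt
Reagents that add atoms: none
Why: Lithium-free Wittig olefination of a non-stabilised ylide under kinetic control (cis-oxaphosphetane) sets the Z geometry of C8=C9, while the second equivalent of base only parks the hydroxyl as its alkoxide and the primary chloride is inert at low temperature.

Step 12
Reactants: 16 (Z)-12-chlorododec-7-en-1-ol
Product: 17 (Z)-12-bromo-1-chlorododec-5-ene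
Conditions: CBr4 (1.2 equiv), PPh3 (1.25 equiv), CH2Cl2, 0 °C
Reagents that add atoms: carbon tetrabromide, BrC(Br)(Br)Br
Why: Appel bromination replaces the primary hydroxyl by SN2 on the alkoxyphosphonium ion, and the poorer leaving group chloride at the far terminus does not exchange at 0 °C.

Step 13
Reactants: 17 (Z)-12-bromo-1-chlorododec-5-ene; 10 N-methoxy-N-methyl-3,5-bis(methoxymethoxy)-4-{3-(methoxymethoxy)-5-[(phenylsulfanyl)methyl]phenoxy}benzamide
Product: 19 (Z)-1-[3,5-bis(methoxymethoxy)-4-{3-(methoxymethoxy)-5-[(phenylsulfanyl)methyl]phenoxy}phenyl]-13-chlorotridec-8-en-1-one, via Grignard reagent 18 (not isolated)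
Conditions: 17 (1.5 equiv), Mg, I2 (cat.), THF, 35 °C; then 10, THF, 0 °C to rt; aq NH4Cl
Reagents that add atoms: none
Why: Magnesium inserts into C-Br much faster than into C-Cl, and the Grignard reagent adds only once because the chelated tetrahedral adduct survives until the quench (Weinreb ketone synthesis), joining C1 to C2 with the whole C2-C13 chain in place.

Step 14
Reactants: 19 (Z)-1-[3,5-bis(methoxymethoxy)-4-{3-(methoxymethoxy)-5-[(phenylsulfanyl)methyl]phenoxy}phenyl]-13-chlorotridec-8-en-1-one
Product: 20 (1R,8Z)-1-[3,5-bis(methoxymethoxy)-4-{3-(methoxymethoxy)-5-[(phenylsulfanyl)methyl]phenoxy}phenyl]-13-chlorotridec-8-en-1-ol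
Conditions: (S)-2-methyl-CBS-oxazaborolidine (0.2 equiv), catecholborane (2 equiv), toluene, -78 to -40 °C; MeOH, then aq NaHCO3
Reagents that add atoms: none
Why: In this Corey-Bakshi-Shibata reduction the ketone binds to the (S)-oxazaborolidine with the large aryl group turned away from the boron substituent, so hydride reaches the Si face and gives the (R)-carbinol, while catecholborane at low temperature does not hydroborate the alkene.

Step 15
Reactants: 20 (1R,8Z)-1-[3,5-bis(methoxymethoxy)-4-{3-(methoxymethoxy)-5-[(phenylsulfanyl)methyl]phenoxy}phenyl]-13-chlorotridec-8-en-1-ol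
Product: 21 C1-O-tert-butyldimethylsilyl ether of 20 (1R,8Z; sulfide and chloride retained)
Conditions: TBSCl (1.5 equiv), imidazole (3 equiv), DMF, rt
Reagents that add atoms: tert-butyldimethylsilyl chloride, CC(C)(C)[Si](C)(C)Cl
Why: Imidazole-promoted O-silylation of the secondary benzylic alcohol does not break the C1-O bond, so the R configuration is retained.

Step 16
Reactants: 21 C1-O-tert-butyldimethylsilyl ether of 20
Product: 23 (1R,8Z) chloro sulfone (ring A CH2SO2Ph; C1-OTBS; C13-Cl), via benzylic sulfoxide 22 (not isolated)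
Conditions: (NH4)6Mo7O24·4H2O (10 mol %), 30% aq H2O2 (5 equiv), EtOH/THF, 0 °C to rt
Reagents that add atoms: hydrogen peroxide, OO
Why: In peroxomolybdate-catalysed S-oxidation the nucleophilic sulfide and then the sulfoxide are oxidised far faster than an unactivated 1,2-dialkyl alkene, a chemoselectivity routinely used when sulfones for Julia-type olefinations are made.

Step 17
Reactants: 23 (1R,8Z) chloro sulfone
Product: 24 (1R,8Z) sulfone iodide seco compound (ring A CH2SO2Ph; C1-OTBS; C13-I; three aryl MOM ethers)
Conditions: NaI (10 equiv), NaHCO3 (buffer), 2-butanone, reflux, dark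
Reagents that add atoms: sodium iodide, [Na+].[I-]
Why: Finkelstein exchange, driven by precipitation of NaCl, turns the dormant chloride into the reactive iodide one step before it is needed.

Step 18
Reactants: 24 (1R,8Z) sulfone iodide seco compound
Product: 26 macrocyclic C14 phenyl sulfone (22-membered ring; 1R,8Z; both C14 epimers), via potassium sulfonyl carbanion 25 (not isolated)
Conditions: KHMDS (1.5 equiv), THF, 0 °C to rt; 24 in THF added by syringe pump over 10 h (final 1 mM)
Reagents that add atoms: none
Why: KHMDS removes one of the two C14 protons, which are benzylic and alpha to the sulfonyl group and by far the most acidic C-H bonds in 24, and carbanion 25 attacks C13 from the rear and expels iodide in an SN2 step that forms C13-C14. The closest known reaction type is the macrocyclising intramolecular alkylation of sulfone-stabilised carbanions by primary halides under high dilution, as used for large carbocycles. The single ring closes in the 22-exo-tet mode, and the rigid diaryl ether and the Z-alkene remove rotors from an otherwise strain-free chain. C14 becomes a stereocentre without any control, which is harmless because step 19 turns it back into CH2, while C1 and the alkene lie far from the reacting atoms. Ring closure must beat dimerisation, E2 loss of HI and attack of the amide base on C13: slow addition keeps the standing concentration of 25 very low, the soft delocalised carbanion prefers substitution, and millimolar hindered KHMDS is too dilute to compete. A second alkylation is held back because the product carbanion is tertiary and shielded, and neither C1-H, the MOM acetals nor the silyl ether respond to this base.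

Step 19
Reactants: 26 macrocyclic C14 phenyl sulfone
Product: 27 (1R,8Z) macrocycle with C14 as CH2 (C1-OTBS; three aryl MOM ethers)
Conditions: Mg turnings (30 equiv), MeOH/THF, rt to 40 °C
Reagents that add atoms: none
Why: In reductive desulfonylation by single-electron transfer the sulfone radical anion fragments to benzenesulfinate and the C14 benzylic radical, which is reduced and protonated faster than a stabilised 6-heptenyl-type radical could add to C9, so both C14 epimers converge on one compound.

Step 20
Reactants: 27 (1R,8Z) macrocycle with C14 as CH2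
Product: 29 (1R,8Z) macrocyclic triphenol C1-OTBS ether, via tris(trimethylsilyl) aryl ether 28 (not isolated)
Conditions: TMSOTf (8 equiv), 2,2'-bipyridyl (12 equiv), MeCN/CH2Cl2, 0 °C to rt; then H2O, rt
Reagents that add atoms: none
Why: In the silyl triflate/bipyridyl cleavage of aromatic MOM ethers each acetal is silylated, its methoxymethyl unit is trapped as an N-alkylbipyridinium salt and the aryl TMS ethers hydrolyse when water is added, all without free Brønsted acid, so C1-O is not ionised and no oxocarbenium ion can attack the electron-rich rings.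

Step 21
Reactants: 29 (1R,8Z) macrocyclic triphenol C1-OTBS ether
Product: 30 target CNP0316989.2 (1R,8Z)
Conditions: TBAF (6 equiv), AcOH (4 equiv), THF, 0 °C to rt, argon
Reagents that add atoms: none
Why: Fluoride-induced desilylation, driven by the strong Si-F bond, cleaves O-Si and not C1-O, so the R configuration is retained, and the acetic acid buffer keeps the phenols from standing as air-sensitive phenoxides.

Compound list
1 | methyl gallate | COC(=O)c1cc(O)c(O)c(O)c1 | starting material
2 | methyl 4-(benzyloxy)-3,5-dihydroxybenzoate | COC(=O)c1cc(O)c(OCc2ccccc2)c(O)c1 | intermediate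
3 | methyl 4-(benzyloxy)-3,5-bis(methoxymethoxy)benzoate | COC(=O)c1cc(OCOC)c(OCc2ccccc2)c(OCOC)c1 | intermediate
4 | methyl 4-hydroxy-3,5-bis(methoxymethoxy)benzoate (ring B phenol) | COC(=O)c1cc(OCOC)c(O)c(OCOC)c1 | intermediate
5 | methyl 3-bromo-5-hydroxybenzoate | COC(=O)c1cc(O)cc(Br)c1 | starting material
6 | methyl 3-bromo-5-(methoxymethoxy)benzoate | COC(=O)c1cc(OCOC)cc(Br)c1 | intermediate
7 | [3-bromo-5-(methoxymethoxy)phenyl]methanol | OCc1cc(OCOC)cc(Br)c1 | intermediate
8 | 1-bromo-3-(methoxymethoxy)-5-[(phenylsulfanyl)methyl]benzene (ring A bromide) | COCOc1cc(Br)cc(CSc2ccccc2)c1 | intermediate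
9 | methyl 3,5-bis(methoxymethoxy)-4-{3-(methoxymethoxy)-5-[(phenylsulfanyl)methyl]phenoxy}benzoate | COCOc1cc(CSc2ccccc2)cc(c1)Oc1c(OCOC)cc(cc1OCOC)C(=O)OC | intermediate
10 | N-methoxy-N-methyl-3,5-bis(methoxymethoxy)-4-{3-(methoxymethoxy)-5-[(phenylsulfanyl)methyl]phenoxy}benzamide | COCOc1cc(CSc2ccccc2)cc(c1)Oc1c(OCOC)cc(cc1OCOC)C(=O)N(C)OC | intermediate
11 | 7-bromoheptan-1-ol | OCCCCCCCBr | starting material
12 | (7-hydroxyheptyl)triphenylphosphonium bromide | OCCCCCCC[P+](c1ccccc1)(c1ccccc1)c1ccccc1.[Br-] | intermediate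
13 | 5-chloropentan-1-ol | OCCCCCCl | starting material
14 | 5-chloropentanal | O=CCCCCCl | intermediate
15 | sodium 7-(triphenylphosphoranylidene)heptan-1-olate (oxido ylide) | [Na+].[O-]CCCCCCC=P(c1ccccc1)(c1ccccc1)c1ccccc1 | intermediate
16 | (Z)-12-chlorododec-7-en-1-ol | OCCCCCC/C=C\CCCCCl | intermediate
17 | (Z)-12-bromo-1-chlorododec-5-ene | BrCCCCCC/C=C\CCCCCl | intermediate
18 | [(Z)-12-chlorododec-7-enyl]magnesium bromide | Br[Mg]CCCCCC/C=C\CCCCCl | intermediate
19 | (Z)-1-[3,5-bis(methoxymethoxy)-4-{3-(methoxymethoxy)-5-[(phenylsulfanyl)methyl]phenoxy}phenyl]-13-chlorotridec-8-en-1-one | COCOc1cc(CSc2ccccc2)cc(c1)Oc1c(OCOC)cc(cc1OCOC)C(=O)CCCCCC/C=C\CCCCCl | intermediate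
20 | (1R,8Z)-1-[3,5-bis(methoxymethoxy)-4-{3-(methoxymethoxy)-5-[(phenylsulfanyl)methyl]phenoxy}phenyl]-13-chlorotridec-8-en-1-ol | COCOc1cc(CSc2ccccc2)cc(c1)Oc1c(OCOC)cc(cc1OCOC)[C@H](O)CCCCCC/C=C\CCCCCl | intermediate
21 | C1-O-TBS ether of 20 (1R,8Z) | COCOc1cc(CSc2ccccc2)cc(c1)Oc1c(OCOC)cc(cc1OCOC)[C@H](O[Si](C)(C)C(C)(C)C)CCCCCC/C=C\CCCCCl | intermediate
22 | benzylic phenyl sulfoxide of 21 (1R,8Z; sulfur epimers) | COCOc1cc(CS(=O)c2ccccc2)cc(c1)Oc1c(OCOC)cc(cc1OCOC)[C@H](O[Si](C)(C)C(C)(C)C)CCCCCC/C=C\CCCCCl | intermediate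
23 | (1R,8Z) chloro sulfone | COCOc1cc(CS(=O)(=O)c2ccccc2)cc(c1)Oc1c(OCOC)cc(cc1OCOC)[C@H](O[Si](C)(C)C(C)(C)C)CCCCCC/C=C\CCCCCl | intermediate
24 | (1R,8Z) sulfone iodide seco compound | COCOc1cc(CS(=O)(=O)c2ccccc2)cc(c1)Oc1c(OCOC)cc(cc1OCOC)[C@H](O[Si](C)(C)C(C)(C)C)CCCCCC/C=C\CCCCI | intermediate
25 | potassium C14 sulfonyl carbanion of 24 | COCOc1cc([CH-]S(=O)(=O)c2ccccc2)cc(c1)Oc1c(OCOC)cc(cc1OCOC)[C@H](O[Si](C)(C)C(C)(C)C)CCCCCC/C=C\CCCCI.[K+] | intermediate
26 | macrocyclic C14 phenyl sulfone (1R,8Z; C14 epimers) | COCOc1cc2cc(c1)Oc1c(OCOC)cc(cc1OCOC)[C@H](O[Si](C)(C)C(C)(C)C)CCCCCC/C=C\CCCCC2S(=O)(=O)c1ccccc1 | intermediate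
27 | desulfonylated macrocycle (1R,8Z; C1-OTBS; tris-MOM) | COCOc1cc2cc(c1)Oc1c(OCOC)cc(cc1OCOC)[C@H](O[Si](C)(C)C(C)(C)C)CCCCCC/C=C\CCCCC2 | intermediate
28 | macrocyclic tris(trimethylsilyl) aryl ether (1R,8Z; C1-OTBS) | C[Si](C)(C)Oc1cc2cc(c1)Oc1c(O[Si](C)(C)C)cc(cc1O[Si](C)(C)C)[C@H](O[Si](C)(C)C(C)(C)C)CCCCCC/C=C\CCCCC2 | intermediate
29 | macrocyclic triphenol C1-OTBS ether (1R,8Z) | Oc1cc2cc(c1)Oc1c(O)cc(cc1O)[C@H](O[Si](C)(C)C(C)(C)C)CCCCCC/C=C\CCCCC2 | intermediate
30 | CNP0316989.2, (1R,8Z) macrocyclic diaryl ether with three phenols and the C1 carbinol | Oc1cc2cc(c1)Oc1c(O)cc(cc1O)[C@H](O)CCCCCC/C=C\CCCCC2 | target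

Total step count: 21.
Longest linear sequence: 14 steps (1, 2, 3, 7, 8, 13 to 21). The ring A branch (4, 5, 6, 7, 8, 13 to 21) is equally long, and the chain branch (9 or 10, 11, 12, 13 to 21) counts 12.

Steps most likely to fail

Step 18. Intermolecular alkylation leading to oligomers may outpace closure of so large a ring, as may loss of the iodide through elimination or attack by the amide base. The fallback keeps the sulfone chemistry for C13-C14 but runs it intermolecularly, and closes the ring at C8=C9 by Z-selective ring-closing metathesis. It sets out from 10.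
- Oct-7-enylmagnesium bromide (from 8-bromooct-1-ene) gives the terminal-alkene ketone F1.
- CBS reduction as in step 14 gives the (R)-alcohol F2.
- TBSCl and imidazole give the silyl ether F3.
- (NH4)6Mo7O24 and H2O2 give the benzylic sulfone F4.
- KHMDS followed by 6-iodohex-1-ene at -78 °C gives the diene sulfone F5 as C14 epimers.
- The cyclometalated catalyst Ru(NO3)(=CH-C6H4-2-OiPr)(C-chelating 1-adamantyl-3-mesitylimidazolin-2-ylidene), in dilute 1,2-dichloroethane under static vacuum, expels ethene and rejoins the route at 26.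

Step 7. C-O bond formation may be sluggish because the phenoxide of 4 is flanked by two MOM-oxy groups and deactivated by the para ester. Protodebromination of 8 or ester cleavage could then take over on long heating. The fallback replaces the hot halide coupling by a room-temperature oxidative Chan-Lam-Evans coupling. It sets out from 8.
- n-BuLi is added to a mixture of 8 and B(OiPr)3 in THF/toluene at -78 °C, and a mild aqueous work-up gives the ring A boronic acid F6.
- Cu(OAc)2, pyridine, 4 Å molecular sieves and air in CH2Cl2 at rt then join F6 to phenol 4 and rejoin the route at 9.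

Step 20. Cleavage of the two crowded ring B acetals may stay incomplete. If forcing is needed, ionisation at C1 may erode the configuration. The fallback moves the acetal cleavage to the ketone oxidation level, where strong Brønsted acid is harmless, and sets C1 again afterwards. It sets out from 27.
- TBAF gives the macrocyclic carbinol F7.
- Dess-Martin periodinane with NaHCO3 gives the macrocyclic aryl ketone F8.
- HCl in MeOH (from AcCl) at 40 °C removes all three MOM groups and gives the trihydroxy ketone F9.
- Noyori-type asymmetric transfer hydrogenation with RuCl(p-cymene)[(R,R)-TsDPEN] in HCO2H/Et3N, which tolerates free phenols and isolated alkenes, delivers the (R)-carbinol and rejoins the route at 30.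

Further compounds
F1 | step 18 | 1-[3,5-bis(methoxymethoxy)-4-{3-(methoxymethoxy)-5-[(phenylsulfanyl)methyl]phenoxy}phenyl]non-8-en-1-one | COCOc1cc(CSc2ccccc2)cc(c1)Oc1c(OCOC)cc(cc1OCOC)C(=O)CCCCCCC=C
F2 | step 18 | (1R)-alcohol from F1 | COCOc1cc(CSc2ccccc2)cc(c1)Oc1c(OCOC)cc(cc1OCOC)[C@H](O)CCCCCCC=C
F3 | step 18 | C1-O-TBS ether of F2 (1R) | COCOc1cc(CSc2ccccc2)cc(c1)Oc1c(OCOC)cc(cc1OCOC)[C@H](O[Si](C)(C)C(C)(C)C)CCCCCCC=C
F4 | step 18 | benzylic phenyl sulfone from F3 (1R) | COCOc1cc(CS(=O)(=O)c2ccccc2)cc(c1)Oc1c(OCOC)cc(cc1OCOC)[C@H](O[Si](C)(C)C(C)(C)C)CCCCCCC=C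
F5 | step 18 | diene sulfone, F4 alkylated at C14 with a hex-5-enyl group (1R; C14 epimers) | COCOc1cc(C(CCCCC=C)S(=O)(=O)c2ccccc2)cc(c1)Oc1c(OCOC)cc(cc1OCOC)[C@H](O[Si](C)(C)C(C)(C)C)CCCCCCC=C
F6 | step 7 | {3-(methoxymethoxy)-5-[(phenylsulfanyl)methyl]phenyl}boronic acid | COCOc1cc(CSc2ccccc2)cc(c1)B(O)O
F7 | step 20 | macrocyclic carbinol tris-MOM ether (1R,8Z) | COCOc1cc2cc(c1)Oc1c(OCOC)cc(cc1OCOC)[C@H](O)CCCCCC/C=C\CCCCC2
F8 | step 20 | macrocyclic C1 ketone tris-MOM ether (8Z) | COCOc1cc2cc(c1)Oc1c(OCOC)cc(cc1OCOC)C(=O)CCCCCC/C=C\CCCCC2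
F9 | step 20 | macrocyclic C1 ketone triphenol (8Z) | Oc1cc2cc(c1)Oc1c(O)cc(cc1O)C(=O)CCCCCC/C=C\CCCCC2
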